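## Retrosynthetic overview
1. The tridepside (rings C–B–A) is cut at its two aryl‑ester C–O bonds. This gives ring A as methyl orsellinate (its free 4‑OH is the nucleophile), ring B as 4‑O‑benzyl‑2‑O‑methylorsellinic acid, and ring C as 2,4‑di‑O‑benzylorsellinic acid.
2. All three units come from one common intermediate, methyl orsellinate, by selective O‑alkylation and saponification.
3. Methyl orsellinate comes from aromatisation (Br2, then hydrogenolysis) of methyl dihydroorsellinate. That compound comes from the key intermolecular Michael addition of methyl acetoacetate to methyl crotonate, with Dieckmann closure in the same pot.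
4. Ring order: there is a single ring‑forming event. The six‑membered carbocycle is made once, aromatised, and supplies rings A, B and C. Assembly then runs A + B, debenzylation, + C, final debenzylation.

Assumption: the target has no stereocentre, stereogenic axis or C=C geometry. It is achiral, the given SMILES defines it completely, and no stereocontrol is needed.

## Route

Step 1
Reactants: 1 methyl acetoacetate; 2 methyl (E)-crotonate
Product: 4 methyl 2-methyl-4,6-dioxocyclohexane-1-carboxylate (methyl dihydroorsellinate; racemic cis/trans + keto/enol mixture), via Michael adduct 3 (not isolated)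
Conditions: NaOMe (1.1 equiv), MeOH, reflux, 16 h; then aq HCl, 0 °C
Reagents that add atoms: none
Why: Intermolecular Michael addition of the acetoacetate enolate to the crotonate β‑carbon forms the key C–C bond and the adduct closes in the same pot by Dieckmann (intramolecular Claisen) condensation, with matched NaOMe/MeOH excluding ester scrambling and deprotonation of the β‑dicarbonyl product pulling all equilibria forward; the two sp3 stereocentres form unselectively and are erased in step 2.

Step 2
Reactants: 4 methyl dihydroorsellinate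
Product: 5 methyl 3,5-dibromo-2,4-dihydroxy-6-methylbenzoate
Conditions: Br2 (3.1 equiv), AcOH, 10 °C → rt, 16 h; pour into H2O, filter
Reagents that add atoms: bromine, BrBr
Why: Bromination–dehydrobromination aromatisation of the enolised β‑dicarbonyl system is driven by the gain of aromaticity, and three equivalents of Br2 deliberately fill both free ring positions so that one crystalline product forms instead of a mixture of partly brominated phenols.

Step 3
Reactants: 5 methyl 3,5-dibromo-2,4-dihydroxy-6-methylbenzoate
Product: 6 methyl 2,4-dihydroxy-6-methylbenzoate (methyl orsellinate)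
Conditions: H2 (1 atm), 10% Pd/C, NaOAc (2.5 equiv), MeOH, rt
Reagents that add atoms: none
Why: Catalytic hydrogenolysis of aryl C–Br bonds is fast on Pd/C when the HBr is buffered by acetate, and the ester and phenols are inert under these conditions.

Compound 6 is divided in three portions for steps 4, 7 and 9.

Step 4
Reactants: 6 methyl orsellinate
Product: 7 methyl 4-(benzyloxy)-2-hydroxy-6-methylbenzoate
Conditions: BnBr (1.05 equiv), K2CO3 (1.2 equiv), acetone, reflux, 8 h
Reagents that add atoms: benzyl bromide, BrCc1ccccc1
Why: Regioselective Williamson etherification, because the 2‑OH is locked in a strong intramolecular hydrogen bond to the ester carbonyl, so a weak base and about one equivalent of halide alkylate only the more acidic, unhindered 4‑OH.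

Step 5
Reactants: 7 methyl 4-(benzyloxy)-2-hydroxy-6-methylbenzoate
Product: 8 methyl 4-(benzyloxy)-2-methoxy-6-methylbenzoate
Conditions: MeI (3 equiv), K2CO3 (3 equiv), DMF, 40 °C, 16 h
Reagents that add atoms: iodomethane, CI
Why: Williamson etherification of the one remaining (chelated) phenol goes to completion with a small, reactive electrophile in excess in a dipolar aprotic solvent.

Step 6
Reactants: 8 methyl 4-(benzyloxy)-2-methoxy-6-methylbenzoate
Product: 9 4-(benzyloxy)-2-methoxy-6-methylbenzoic acid
Conditions: KOH (10 equiv), DMSO–H2O (4:1), 90 °C, 16 h; then 2 M HCl, 0 °C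
Reagents that add atoms: potassium hydroxide, [K+].[OH-] (delivers the new carboxyl oxygen)
Why: Saponification (BAc2) of the di‑ortho‑substituted benzoate succeeds with poorly solvated hydroxide in hot aqueous DMSO, both ethers are base‑stable, and cold acidification avoids decarboxylation.

Step 7
Reactants: 6 methyl orsellinate
Product: 10 methyl 2,4-bis(benzyloxy)-6-methylbenzoate
Conditions: BnBr (2.5 equiv), K2CO3 (3 equiv), DMF, 60 °C, 12 h
Reagents that add atoms: benzyl bromide, BrCc1ccccc1
Why: Exhaustive Williamson etherification, in which excess halide and base in warm DMF also alkylate the chelated 2‑OH.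

Step 8
Reactants: 10 methyl 2,4-bis(benzyloxy)-6-methylbenzoate
Product: 11 2,4-bis(benzyloxy)-6-methylbenzoic acid
Conditions: KOH (10 equiv), DMSO–H2O (4:1), 90 °C, 16 h; then 2 M HCl, 0 °C
Reagents that add atoms: potassium hydroxide, [K+].[OH-] (delivers the new carboxyl oxygen)
Why: The same forcing saponification of a hindered benzoate as in step 6, with benzyl ethers untouched by base.

Step 9
Reactants: 9 4-(benzyloxy)-2-methoxy-6-methylbenzoic acid; 6 methyl orsellinate
Product: 13 methyl 4-{[4-(benzyloxy)-2-methoxy-6-methylbenzoyl]oxy}-2-hydroxy-6-methylbenzoate, via mixed trifluoroacetic anhydride 12 (not isolated)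
Conditions: TFAA (4 equiv), dry toluene, 0 °C → rt, 6 h; aq NaHCO3 wash
Reagents that add atoms: trifluoroacetic anhydride, O=C(OC(=O)C(F)(F)F)C(F)(F)F (its CF3CO group sits only in intermediate 12 and leaves again; no atom of it remains in 13)
Why: Mixed‑anhydride esterification (classical depside coupling), in which the electron‑rich hindered acid is activated with acylium character that overcomes the di‑ortho substitution, and only the free 4‑OH of 6 is acylated because the 2‑OH is chelated to the ester and any aryl trifluoroacetate is hydrolysed on work‑up.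

Step 10
Reactants: 13 benzyl-protected didepside
Product: 14 methyl 2-hydroxy-4-[(4-hydroxy-2-methoxy-6-methylbenzoyl)oxy]-6-methylbenzoate
Conditions: H2 (1 atm), 10% Pd/C, EtOAc, rt
Reagents that add atoms: none
Why: Hydrogenolysis of the benzyl aryl ether is neutral and leaves aryl and methyl esters intact, and the non‑nucleophilic solvent excludes alcoholysis of the depside bond.

Step 11
Reactants: 11 2,4-bis(benzyloxy)-6-methylbenzoic acid; 14 didepside phenol
Product: 16 methyl 4-{[4-{[2,4-bis(benzyloxy)-6-methylbenzoyl]oxy}-2-methoxy-6-methylbenzoyl]oxy}-2-hydroxy-6-methylbenzoate, via mixed trifluoroacetic anhydride 15 (not isolated)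
Conditions: TFAA (4 equiv), dry toluene–CH2Cl2 (3:1), 0 °C → rt, 8 h; aq NaHCO3 wash
Reagents that add atoms: trifluoroacetic anhydride, O=C(OC(=O)C(F)(F)F)C(F)(F)F (its CF3CO group sits only in intermediate 15 and leaves again; no atom of it remains in 16)
Why: The same mixed‑anhydride depside esterification, selective for the unchelated 4′‑OH of ring B over the ester‑chelated 2‑OH of ring A, at a temperature where the existing depside bond does not exchange.

Step 12
Reactants: 16 dibenzyl-protected tridepside
Product: 17 methyl 4-{[4-[(2,4-dihydroxy-6-methylbenzoyl)oxy]-2-methoxy-6-methylbenzoyl]oxy}-2-hydroxy-6-methylbenzoate (target)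
Conditions: H2 (1 atm), 10% Pd/C, EtOAc, rt
Reagents that add atoms: none
Why: Double hydrogenolysis of the benzyl ethers under neutral, non‑alcoholic conditions frees both ring C phenols without touching the three ester linkages; no stereocentre exists or is created.

## Compound list
1 | methyl acetoacetate | CC(=O)CC(=O)OC | starting material
2 | methyl (E)-crotonate | C/C=C/C(=O)OC | starting material
3 | dimethyl 2-acetyl-3-methylpentanedioate (Michael adduct; stereoisomer mixture; not isolated) | COC(=O)CC(C)C(C(C)=O)C(=O)OC | intermediate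
4 | methyl 2-methyl-4,6-dioxocyclohexane-1-carboxylate (methyl dihydroorsellinate; stereoisomer/enol mixture) | COC(=O)C1C(C)CC(=O)CC1=O | intermediate
5 | methyl 3,5-dibromo-2,4-dihydroxy-6-methylbenzoate | COC(=O)c1c(C)c(Br)c(O)c(Br)c1O | intermediate
6 | methyl 2,4-dihydroxy-6-methylbenzoate (methyl orsellinate) | COC(=O)c1c(C)cc(O)cc1O | intermediate
7 | methyl 4-(benzyloxy)-2-hydroxy-6-methylbenzoate | COC(=O)c1c(C)cc(OCc2ccccc2)cc1O | intermediate
8 | methyl 4-(benzyloxy)-2-methoxy-6-methylbenzoate | COC(=O)c1c(C)cc(OCc2ccccc2)cc1OC | intermediate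
9 | 4-(benzyloxy)-2-methoxy-6-methylbenzoic acid | OC(=O)c1c(C)cc(OCc2ccccc2)cc1OC | intermediate
10 | methyl 2,4-bis(benzyloxy)-6-methylbenzoate | COC(=O)c1c(C)cc(OCc2ccccc2)cc1OCc3ccccc3 | intermediate
11 | 2,4-bis(benzyloxy)-6-methylbenzoic acid | OC(=O)c1c(C)cc(OCc2ccccc2)cc1OCc3ccccc3 | intermediate
12 | 4-(benzyloxy)-2-methoxy-6-methylbenzoic trifluoroacetic anhydride (not isolated) | COc1cc(OCc2ccccc2)cc(C)c1C(=O)OC(=O)C(F)(F)F | intermediate
13 | methyl 4-{[4-(benzyloxy)-2-methoxy-6-methylbenzoyl]oxy}-2-hydroxy-6-methylbenzoate | COC(=O)c1c(C)cc(OC(=O)c2c(C)cc(OCc3ccccc3)cc2OC)cc1O | intermediate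
14 | methyl 2-hydroxy-4-[(4-hydroxy-2-methoxy-6-methylbenzoyl)oxy]-6-methylbenzoate | COC(=O)c1c(C)cc(OC(=O)c2c(C)cc(O)cc2OC)cc1O | intermediate
15 | 2,4-bis(benzyloxy)-6-methylbenzoic trifluoroacetic anhydride (not isolated) | Cc1cc(OCc2ccccc2)cc(OCc3ccccc3)c1C(=O)OC(=O)C(F)(F)F | intermediate
16 | methyl 4-{[4-{[2,4-bis(benzyloxy)-6-methylbenzoyl]oxy}-2-methoxy-6-methylbenzoyl]oxy}-2-hydroxy-6-methylbenzoate | COC(=O)c1c(C)cc(OC(=O)c2c(C)cc(OC(=O)c3c(C)cc(OCc4ccccc4)cc3OCc5ccccc5)cc2OC)cc1O | intermediate
17 | methyl 4-{[4-[(2,4-dihydroxy-6-methylbenzoyl)oxy]-2-methoxy-6-methylbenzoyl]oxy}-2-hydroxy-6-methylbenzoate (achiral) | COC(=O)c1c(C)cc(OC(=O)c2c(C)cc(OC(=O)c3c(C)cc(O)cc3O)cc2OC)cc1O | target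

## Counts
Total steps: 12. Longest linear sequence: 10 (steps 1, 2, 3, 4, 5, 6, 9, 10, 11, 12). Steps 7 and 8 form the side branch to ring C.

## Three steps most likely to fail, with fallbacks

**Step 2 (bromination–aromatisation).** The risk is incomplete aromatisation, or over‑oxidation to bromodienones that lowers the yield of 5. The fallback sets out from 1 and comes back to the route at 6, so no oxidation or debromination is needed. Compound 1 is converted into its sodium enolate (NaH, THF, 0 °C), and half of it is taken on to the dianion (n‑BuLi, 0.5 equiv per 1, −78 °C). The dianion γ‑carbon attacks the ester of a second molecule in an intermolecular Claisen condensation to give methyl 3,5,7-trioxooctanoate F1. On warming to reflux this cyclises by intramolecular aldol condensation (C2 onto C7), loses water and tautomerises to 6 after an HCl quench.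

**Step 9 (first depside coupling).** The risk is acylation at both hydroxyls of 6, or at the wrong one. The fallback sets out from 6 (with acid 9) and comes back at 14. It removes the selectivity question by masking.
- Compound 6 is allylated selectively at O‑4 (allyl bromide 1.05 equiv, K2CO3, acetone, reflux) to methyl 4-(allyloxy)-2-hydroxy-6-methylbenzoate F2.
- F2 is benzylated at O‑2 (BnBr, K2CO3, DMF, 60 °C) to methyl 4-(allyloxy)-2-(benzyloxy)-6-methylbenzoate F3.
- F3 is deallylated (cat. Pd(PPh3)4, morpholine, THF, rt) to methyl 2-(benzyloxy)-4-hydroxy-6-methylbenzoate F4, which has a single free OH.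
- Coupling F4 with 9 through 12 (TFAA, toluene) gives methyl 2-(benzyloxy)-4-{[4-(benzyloxy)-2-methoxy-6-methylbenzoyl]oxy}-6-methylbenzoate F5.
- Hydrogenolysis (H2, Pd/C, EtOAc) removes both benzyl groups at once and delivers 14.

**Step 11 (second depside coupling).** The risks are the bulk of the 2‑benzyloxy‑6‑methyl acid 11, the poor solubility of 14, and acid‑promoted exchange of the existing depside bond. The fallback sets out from 7 (with phenol 14) and comes back at the target 17. It uses a smaller acyl donor and neutral carbodiimide coupling.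
- Compound 7 is saponified (KOH, aq DMSO, 90 °C; cold HCl) to 4-(benzyloxy)-2-hydroxy-6-methylbenzoic acid F6. Its chelated ortho‑OH does not compete as a nucleophile.
- DCC in dry toluene converts F6 into O-[4-(benzyloxy)-2-hydroxy-6-methylbenzoyl]-N,N'-dicyclohexylisourea F7.
- F7 acylates the 4′‑OH of 14 to give methyl 4-{[4-{[4-(benzyloxy)-2-hydroxy-6-methylbenzoyl]oxy}-2-methoxy-6-methylbenzoyl]oxy}-2-hydroxy-6-methylbenzoate F8.
- Hydrogenolysis (H2, Pd/C, EtOAc) of the single benzyl ether gives 17.

## Further compounds
F1 | step 2 | methyl 3,5,7-trioxooctanoate | CC(=O)CC(=O)CC(=O)CC(=O)OC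
F2 | step 9 | methyl 4-(allyloxy)-2-hydroxy-6-methylbenzoate | COC(=O)c1c(C)cc(OCC=C)cc1O
F3 | step 9 | methyl 4-(allyloxy)-2-(benzyloxy)-6-methylbenzoate | COC(=O)c1c(C)cc(OCC=C)cc1OCc2ccccc2
F4 | step 9 | methyl 2-(benzyloxy)-4-hydroxy-6-methylbenzoate | COC(=O)c1c(C)cc(O)cc1OCc2ccccc2
F5 | step 9 | methyl 2-(benzyloxy)-4-{[4-(benzyloxy)-2-methoxy-6-methylbenzoyl]oxy}-6-methylbenzoate | COC(=O)c1c(C)cc(OC(=O)c2c(C)cc(OCc3ccccc3)cc2OC)cc1OCc4ccccc4
F6 | step 11 | 4-(benzyloxy)-2-hydroxy-6-methylbenzoic acid | OC(=O)c1c(C)cc(OCc2ccccc2)cc1O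
F7 | step 11 | O-[4-(benzyloxy)-2-hydroxy-6-methylbenzoyl]-N,N'-dicyclohexylisourea | Cc1cc(OCc2ccccc2)cc(O)c1C(=O)OC(=NC3CCCCC3)NC4CCCCC4
F8 | step 11 | methyl 4-{[4-{[4-(benzyloxy)-2-hydroxy-6-methylbenzoyl]oxy}-2-methoxy-6-methylbenzoyl]oxy}-2-hydroxy-6-methylbenzoate | COC(=O)c1c(C)cc(OC(=O)c2c(C)cc(OC(=O)c3c(C)cc(OCc4ccccc4)cc3O)cc2OC)cc1O
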